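The numbers are assumed; the rest is arithmetic.

The charges below are equal; the vessels differ.

    2 first chain carrier → ended chains A (k1 = 3.6 × 10⁷ /M/s)
    reagent + first chain carrier → target + second chain carrier (k2 = 1.9 × 10⁵ /M/s)
    first chain carrier → ended carrier (k3 = 320 /s)
    starting material + second chain carrier → by-product + first chain carrier (k4 = 4.4 × 10⁵ /M/s)
    2 second chain carrier → ended chains B (k5 = 9.4 × 10⁸ /M/s)
    initiator → 2 initiating radical (k6 = 5.8 × 10⁻⁴ /s)
    starting material + initiating radical → capped initiator + first chain carrier (k7 = 2.1 × 10⁶ /M/s)

| flask | starting material | reagent | initiator | time | remark |
|---|---|---|---|---|---|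
| theta | 0.24 M | 0.228 M | 4.8 mM | 15 min | everything together in a closed stirred flask, run for 15 min |
| zeta | 0.24 M | 0.228 M | 4.8 mM |  | one stirred flow tank at steady state, fed with the mixture as stated, mean residence time 15 min |
| epsilon | 0.24 M | 0.228 M | 4.8 mM |  | one stirred flow tank at steady state, fed with the mixture as stated, mean residence time 150 min |
| alpha | 0.24 M (fed, over 12.0 min) | 0.228 M | 4.8 mM | 15 min | all but starting material at the start; starting material goes in evenly over 12.0 min, the run ends at 15 min |

- percentages count the starting material that a species holds: one ended chains A counts as two
- for a step with 2 of a species take k times the square, and two of it per event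
- the stated concentrations are those of everything mixed, before any reaction; amounts are the same in each set-up
- the feed brings no volume worth counting
- run time (theta): 15 min

- the set-up with the highest amount of target at the outlet or at the end, in percent of the starting material put in ("none" if the first two lie within 2 percentage points) (theta / zeta / epsilon / alpha / none)
- amount of target at the outlet or at the end, in percent of the starting material put in, theta
- amount of target at the outlet or at the end, in percent of the starting material put in, zeta
- amount of target at the outlet or at the end, in percent of the starting material put in, epsilon
- amount of target at the outlet or at the end, in percent of the starting material put in, alpha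

1. Follow one first chain carrier at its fork, at the start of theta. The target step takes it at 43300 /s, and the step to ended carrier takes it at 320 /s, so it turns about 135 times before it ends (this is the kinetic chain length).

2. The other ends, still at the start of theta, are reckoned from the level of first chain carrier, about 1.74 × 10⁻⁸ M. Coupling of first chain carriers runs at 1.25 /s, far below 320 /s. Second chain carriers are reckoned near 7.14 × 10⁻⁹ M, and their chance of coupling per turn, 1.27 × 10⁻⁴, is well below the 0.00739 of ending as ended carrier.

3. While chains end as ended carrier, each spent initiator gives two chains, and chain length is proportional to reagent present. Reagent therefore falls by a factor e for each 0.842 mM of initiator spent: the chain dose m, the constant of the ending step divided by twice that of the target step. With ΔN the initiator spent, S = ΔN/m. The fraction of reagent left is exp(−S) in a closed flask and one over (one plus S) in a tank.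

4. The reckoning by hand, with target equal to reagent used:
- Theta: ΔN is 1.95 mM, S is 2.32, target 85.6%.
- Zeta: ΔN is 1.65 mM, S is 1.95, target 62.9%.
- Epsilon: ΔN is 4.03 mM, S is 4.78, target 78.6%.
- Alpha: the reckoning stops here, since the coupling comparison above used the whole 0.24 M of starting material, which alpha receives over 12.0 min.

5. The forecast names theta, with 85.4%, 62.5%, 78.5% and 76% for theta, zeta, epsilon and alpha. Its own note: “these are quick hand estimates, and the semi-batch figure is the roughest”. The forecast's numbers are not those of the hand reckoning, which gives none for alpha.

6. The simulation gives theta as best, with 85.3%, 62.6%, 78.5% and 77.4% in the same order.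

Alpha ends with 5.27 × 10⁻⁴ M of ended chains B. Each holds two carriers, so each counts as one initiator lost to the count. That leaves 1.42 mM of useful ΔN, so S is 1.69 and the reagent left is 18.5%; the flask shows 18%. The neighbour is alpha with 0.96 M of starting material, and it holds 9.16 × 10⁻⁵ M of ended chains B. Its useful ΔN is 1.86 mM, S is 2.21, and target comes to 21.1% of its charge; the flask gives 21.1%.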